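The route rests on building ring A instead of substituting a phloroglucinol. Its oxygens on C5, C7 and C8a have different fates, and C8, flanked by two of them, holds the side chain. A thermal Danheiser benzannulation merges 3-ethoxycyclobutenone (C8a, C4a, C5, C6) with a triisopropylsiloxyalkyne carrying a prenyl group (C7, C8). In one operation C8–C8a and C6–C7 are made and the benzene ring is closed, with ethyl ether on C5, silyl ether on C7 and a single free hydroxyl on C8a beside the chain. This hydroxyl steers formylation to C4a and closes ring C. Asymmetric aryl addition to the chromone sets C2, and chain oxidation and acetylation come last.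

Key step: step 3

Assumption: the facial bias of t-BuPyOx on the chromone is taken to match its bias on cyclic enones, which points to the (R)-ligand for the 2S product; both antipodes are commercial, and the choice is to be confirmed on the first run by the circular dichroism of the flavanone.

Step 1
Reactants: 1 diketene (4-methylideneoxetan-2-one); 2 ethoxyethyne
Product: 4 3-ethoxycyclobut-2-en-1-one, via ketene 3 (not isolated)
Conditions: 1 cracked in a hot tube (ca. 550 °C, N2 stream); gas led into 2, CH2Cl2, 0 °C → rt; distillation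
Reagents that add atoms: none
Why: Retro-[2+2] cracking of diketene supplies ketene, which undergoes the known [2+2] cycloaddition with the alkoxyalkyne, the nucleophilic terminal alkyne carbon bonding to the ketene carbonyl carbon so that the ethoxy group ends at C3 of the cyclobutenone.

Step 2
Reactants: 5 ethyl 4-methylpent-3-enoate
Product: 8 triisopropyl[(5-methylhex-4-en-1-yn-1-yl)oxy]silane, via dibromo enolate 6 (not isolated), via lithium ynolate 7 (not isolated)
Conditions: CH2Br2, LiTMP (2.2 equiv), THF, −90 °C, then 5; n-BuLi, −78 °C → rt; i-Pr3SiOTf, −78 → 0 °C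
Reagents that add atoms: dibromomethane BrCBr; triisopropylsilyl trifluoromethanesulfonate CC(C)[Si](C(C)C)(C(C)C)OS(=O)(=O)C(F)(F)F
Why: Kowalski ester homologation, in which pre-formed LiCHBr2 should add to the ester faster than it deprotonates the allylic α-position, collapse and deprotonation give dibromo enolate 6, bromine–lithium exchange triggers loss of LiBr with a 1,2-shift to ynolate 7, and the bulky silyl triflate traps 7 on oxygen rather than on carbon.

Step 3
Reactants: 4 3-ethoxycyclobut-2-en-1-one; 8 triisopropyl[(5-methylhex-4-en-1-yn-1-yl)oxy]silane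
Product: 13 5-ethoxy-2-(3-methylbut-2-enyl)-3-(triisopropylsilyloxy)phenol, via vinylketene 9 (not isolated), via vinylcyclobutenone 10 (not isolated), via dienylketene 11 (not isolated), via cyclohexadienone 12 (not isolated)
Conditions: 8 (1.3 equiv), PhMe (0.5 M), argon, sealed tube, 110 °C, then 135 °C until 10 is consumed
Reagents that add atoms: none
Why: Heating opens 4 by 4π electrocyclic cleavage of its C1–C4 bond to vinylketene 9, whose ketene C=C adds across the alkyne of 8 in a [2+2] cycloaddition to give 10; a second 4π opening leads to dienylketene 11, and 6π electrocyclisation to 12 followed by tautomerisation gives phenol 13. The closest known reaction is the Danheiser benzannulation of cyclobutenones with triisopropylsiloxyalkynes to resorcinol monosilyl ethers, applied here to a cyclobutenone that carries an alkoxy group at C3. Ring A, the only ring that persists, closes by the thermally allowed disrotatory 6π electrocyclisation joining the ketene carbon (C8a) to the terminal methylene (C4a), whereas the two lasting new bonds C8–C8a and C6–C7 come from the [2+2] event. No stereocentre survives, since the one in racemic 10 is lost on ring opening. The step needs regiocontrol in the [2+2] addition, and the polarity of the ynol ether provides it: the nucleophilic carbon, which bears the prenyl group, attacks the ketene carbonyl carbon, so the chain lands between the new hydroxyl and the silyl ether. It also needs 9 to choose the alkyne over the prenyl alkene and over phenol already formed, which the far higher ketenophilicity of the ynol ether and its use in excess should ensure.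

Step 4
Reactants: 13 5-ethoxy-2-(3-methylbut-2-enyl)-3-(triisopropylsilyloxy)phenol
Product: 15 6-ethoxy-2-hydroxy-3-(3-methylbut-2-enyl)-4-(triisopropylsilyloxy)benzaldehyde, via hydroxymethylphenol 14 (not isolated)
Conditions: MgCl2 (anhydrous), Et3N, (CH2O)n, MeCN, reflux; cold aq. citric acid
Reagents that add atoms: paraformaldehyde (as formaldehyde) C=O
Why: Casnati–Skattebøl ortho-formylation, in which the magnesium phenoxide binds formaldehyde and delivers it through a six-membered chelate to the ortho carbon only (C8 is blocked and C6 is out of reach), a second formaldehyde oxidises 14 by hydride transfer, and the non-acidic medium keeps the o-prenylphenol from cyclising to a chroman.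

Step 5
Reactants: 15 6-ethoxy-2-hydroxy-3-(3-methylbut-2-enyl)-4-(triisopropylsilyloxy)benzaldehyde
Product: 16 3-ethoxy-2-(1-hydroxyprop-2-ynyl)-6-(3-methylbut-2-enyl)-5-(triisopropylsilyloxy)phenol (racemic)
Conditions: HC≡CMgBr (2.5 equiv), THF, 0 °C → rt; aq. NH4Cl; used crude
Reagents that add atoms: ethynylmagnesium bromide C#C[Mg]Br
Why: Grignard 1,2-addition to the aldehyde after the first equivalent has deprotonated the phenol; the carbinol centre forms as a racemate and is erased in step 6.

Step 6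
Reactants: 16 3-ethoxy-2-(1-hydroxyprop-2-ynyl)-6-(3-methylbut-2-enyl)-5-(triisopropylsilyloxy)phenol
Product: 18 5-ethoxy-8-(3-methylbut-2-enyl)-7-(triisopropylsilyloxy)-4H-chromen-4-one, via ynone 17 (not isolated)
Conditions: MnO2 (activated, excess), CH2Cl2, rt; filter; DMAP (10 mol%), CH2Cl2, rt
Reagents that add atoms: none
Why: MnO2 oxidises the benzylic–propargylic alcohol to ynone 17, and DMAP-catalysed 6-endo-dig oxa-Michael cyclisation of the o-alkynoylphenol closes ring C through the only free hydroxyl (on C8a), which fixes the chain at C8.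

Step 7
Reactants: 18 5-ethoxy-8-(3-methylbut-2-enyl)-7-(triisopropylsilyloxy)-4H-chromen-4-one
Product: 20 5-hydroxy-8-(3-methylbut-2-enyl)-7-(triisopropylsilyloxy)-4H-chromen-4-one, via dichloroboryl ether 19 (not isolated)
Conditions: BCl3 (1 M in CH2Cl2, 1.5 equiv), 2,6-di-tert-butylpyridine (0.3 equiv), CH2Cl2, −78 → −20 °C; cold aq. NaHCO3
Reagents that add atoms: none
Why: Chelation-directed Lewis acid ether cleavage, in which BCl3 is held between the C4 carbonyl and the peri C5 ether oxygen, chloride removes the ethyl group by SN2 attack and hydrolysis of 19 frees the phenol; it is run on the achiral chromone with a hindered pyridine as proton trap, so no stereocentre or allylic ester is exposed and the prenyl alkene meets no HCl.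

Step 8
Reactants: 21 4-bromobenzene-1,2-diol
Product: 22 4-bromo-1,2-bis(tert-butyldimethylsilyloxy)benzene
Conditions: TBSCl (2.4 equiv), imidazole, DMF, rt
Reagents that add atoms: tert-butyldimethylsilyl chloride CC(C)(C)[Si](C)(C)Cl
Why: Imidazole-promoted O-silylation of both phenols; silyl ethers are chosen because they fall together with the C7 silyl ether in the last step under conditions that spare the allylic acetate.

Step 9
Reactants: 22 4-bromo-1,2-bis(tert-butyldimethylsilyloxy)benzene
Product: 25 [3,4-bis(tert-butyldimethylsilyloxy)phenyl]boronic acid, via aryllithium 23 (not isolated), via lithium borate 24 (not isolated)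
Conditions: n-BuLi, THF, −78 °C; B(Oi-Pr)3, −78 °C → rt; 1 M HCl, 0 °C, brief
Reagents that add atoms: triisopropyl borate CC(C)OB(OC(C)C)OC(C)C; water O
Why: Bromine–lithium exchange followed by electrophilic borylation and hydrolysis; the lithium sits meta and para to the silyloxy groups, so no ortho O-to-C silyl shift can intervene.

Step 10
Reactants: 20 5-hydroxy-8-(3-methylbut-2-enyl)-7-(triisopropylsilyloxy)-4H-chromen-4-one; 25 [3,4-bis(tert-butyldimethylsilyloxy)phenyl]boronic acid
Product: 26 (2S)-2-[3,4-bis(tert-butyldimethylsilyloxy)phenyl]-5-hydroxy-8-(3-methylbut-2-enyl)-7-(triisopropylsilyloxy)chroman-4-one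
Conditions: 25 (2 equiv), Pd(OCOCF3)2 (7 mol%), (R)-t-BuPyOx [(R)-4-tert-butyl-2-(pyridin-2-yl)-4,5-dihydrooxazole, 9 mol%], H2O (5 equiv), ClCH2CH2Cl, 60 °C, no hexafluorophosphate additive
Reagents that add atoms: none
Why: Palladium-catalysed asymmetric conjugate addition of an arylboronic acid to a chromone (transmetalation to the cationic divalent palladium–PyOx complex, enantiodetermining carbopalladation of C2=C3, protonolysis of the palladium enolate by water), in which the tert-butyl group of the (R)-ligand shields one face so that the aryl group should reach the Re face of C2 and set 2S, while the trisubstituted prenyl alkene inserts far more slowly than the enone.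

Step 11
Reactants: 26 (2S)-2-[3,4-bis(tert-butyldimethylsilyloxy)phenyl]-5-hydroxy-8-(3-methylbut-2-enyl)-7-(triisopropylsilyloxy)chroman-4-one
Product: 27 (2S)-2-[3,4-bis(tert-butyldimethylsilyloxy)phenyl]-5-hydroxy-8-[(2E)-4-hydroxy-3-methylbut-2-enyl]-7-(triisopropylsilyloxy)chroman-4-one
Conditions: SeO2 (0.4 equiv), t-BuOOH (in decane, 3 equiv), CH2Cl2, 0 °C → rt; stopped before over-oxidation, unreacted 26 recycled
Reagents that add atoms: selenium dioxide O=[Se]=O; tert-butyl hydroperoxide CC(C)(C)OO
Why: Riley allylic oxidation in its catalytic SeO2/t-BuOOH form, in which the ene reaction at the more substituted alkene terminus and the [2,3]-sigmatropic shift of the allylseleninic acid deliver oxygen to the methyl group trans to the ring A methylene and so fix the E geometry, while the mild temperature leaves C2, C3 and the silyl ethers alone.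

Step 12
Reactants: 27 (2S)-2-[3,4-bis(tert-butyldimethylsilyloxy)phenyl]-5-hydroxy-8-[(2E)-4-hydroxy-3-methylbut-2-enyl]-7-(triisopropylsilyloxy)chroman-4-one
Product: 28 (2E)-4-[(2S)-2-[3,4-bis(tert-butyldimethylsilyloxy)phenyl]-5-hydroxy-4-oxo-7-(triisopropylsilyloxy)chroman-8-yl]-2-methylbut-2-enyl acetate
Conditions: Ac2O (1.2 equiv), pyridine, CH2Cl2, 0 °C
Reagents that add atoms: acetic anhydride CC(=O)OC(C)=O
Why: O-acylation under mild base, in which the primary allylic alcohol is acetylated much faster than the C5 hydroxyl (tied up in a hydrogen bond to the C4 carbonyl) and every other phenol is silylated.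

Step 13
Reactants: 28 (2E)-4-[(2S)-2-[3,4-bis(tert-butyldimethylsilyloxy)phenyl]-5-hydroxy-4-oxo-7-(triisopropylsilyloxy)chroman-8-yl]-2-methylbut-2-enyl acetate
Product: 29 Kanzonol S, (2E)-4-[(2S)-2-(3,4-dihydroxyphenyl)-5,7-dihydroxy-4-oxochroman-8-yl]-2-methylbut-2-enyl acetate
Conditions: Et3N·3HF, THF, 0 °C → rt
Reagents that add atoms: none
Why: Fluoride-mediated cleavage of the three aryl silyl ethers, driven by Si–F bond formation; the slightly acidic amine–HF reagent avoids phenoxide formation, so retro-oxa-Michael racemisation at C2, acetate loss and attack of the C7 oxygen on the allylic acetate should all be avoided.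

Compound list
1 | diketene (4-methylideneoxetan-2-one) | C=C1CC(=O)O1 | starting material
2 | ethoxyethyne | CCOC#C | starting material
3 | ketene | C=C=O | intermediate
4 | 3-ethoxycyclobut-2-en-1-one | CCOC1=CC(=O)C1 | intermediate
5 | ethyl 4-methylpent-3-enoate | CCOC(=O)CC=C(C)C | starting material
6 | lithium 1,1-dibromo-5-methylhexa-1,4-dien-2-olate | [Li+].[O-]C(CC=C(C)C)=C(Br)Br | intermediate
7 | lithium 5-methylhex-4-en-1-yn-1-olate | [Li+].[O-]C#CCC=C(C)C | intermediate
8 | triisopropyl[(5-methylhex-4-en-1-yn-1-yl)oxy]silane | CC(C)=CCC#CO[Si](C(C)C)(C(C)C)C(C)C | intermediate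
9 | 3-ethoxybuta-1,3-dien-1-one (vinylketene) | C=C(OCC)C=C=O | intermediate
10 | 4-(1-ethoxyethenyl)-2-(3-methylbut-2-enyl)-3-(triisopropylsilyloxy)cyclobut-2-en-1-one (racemic) | C=C(OCC)C1C(=O)C(CC=C(C)C)=C1O[Si](C(C)C)(C(C)C)C(C)C | intermediate
11 | 5-ethoxy-2-(3-methylbut-2-enyl)-3-(triisopropylsilyloxy)hexa-1,3,5-trien-1-one (ketene and ethoxyvinyl groups cis on C3=C4) | O=C=C(CC=C(C)C)/C(O[Si](C(C)C)(C(C)C)C(C)C)=C\C(=C)OCC | intermediate
12 | 5-ethoxy-2-(3-methylbut-2-enyl)-3-(triisopropylsilyloxy)cyclohexa-2,4-dien-1-one | O=C1CC(OCC)=CC(O[Si](C(C)C)(C(C)C)C(C)C)=C1CC=C(C)C | intermediate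
13 | 5-ethoxy-2-(3-methylbut-2-enyl)-3-(triisopropylsilyloxy)phenol | CCOc1cc(O)c(CC=C(C)C)c(O[Si](C(C)C)(C(C)C)C(C)C)c1 | intermediate
14 | 3-ethoxy-2-(hydroxymethyl)-6-(3-methylbut-2-enyl)-5-(triisopropylsilyloxy)phenol (present as its magnesium salt) | CCOc1cc(O[Si](C(C)C)(C(C)C)C(C)C)c(CC=C(C)C)c(O)c1CO | intermediate
15 | 6-ethoxy-2-hydroxy-3-(3-methylbut-2-enyl)-4-(triisopropylsilyloxy)benzaldehyde | CCOc1cc(O[Si](C(C)C)(C(C)C)C(C)C)c(CC=C(C)C)c(O)c1C=O | intermediate
16 | 3-ethoxy-2-(1-hydroxyprop-2-ynyl)-6-(3-methylbut-2-enyl)-5-(triisopropylsilyloxy)phenol (racemic) | CCOc1cc(O[Si](C(C)C)(C(C)C)C(C)C)c(CC=C(C)C)c(O)c1C(O)C#C | intermediate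
17 | 1-[6-ethoxy-2-hydroxy-3-(3-methylbut-2-enyl)-4-(triisopropylsilyloxy)phenyl]prop-2-yn-1-one | CCOc1cc(O[Si](C(C)C)(C(C)C)C(C)C)c(CC=C(C)C)c(O)c1C(=O)C#C | intermediate
18 | 5-ethoxy-8-(3-methylbut-2-enyl)-7-(triisopropylsilyloxy)-4H-chromen-4-one | CCOc1cc(O[Si](C(C)C)(C(C)C)C(C)C)c(CC=C(C)C)c2occc(=O)c12 | intermediate
19 | 5-(dichloroboryloxy)-8-(3-methylbut-2-enyl)-7-(triisopropylsilyloxy)-4H-chromen-4-one (boron also bound to the C4 carbonyl oxygen) | CC(C)=CCc1c(O[Si](C(C)C)(C(C)C)C(C)C)cc(OB(Cl)Cl)c2c1occc2=O | intermediate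
20 | 5-hydroxy-8-(3-methylbut-2-enyl)-7-(triisopropylsilyloxy)-4H-chromen-4-one | CC(C)=CCc1c(O[Si](C(C)C)(C(C)C)C(C)C)cc(O)c2c1occc2=O | intermediate
21 | 4-bromobenzene-1,2-diol | Oc1ccc(Br)cc1O | starting material
22 | 4-bromo-1,2-bis(tert-butyldimethylsilyloxy)benzene | CC(C)(C)[Si](C)(C)Oc1ccc(Br)cc1O[Si](C)(C)C(C)(C)C | intermediate
23 | [3,4-bis(tert-butyldimethylsilyloxy)phenyl]lithium | [Li]c1ccc(O[Si](C)(C)C(C)(C)C)c(O[Si](C)(C)C(C)(C)C)c1 | intermediate
24 | lithium [3,4-bis(tert-butyldimethylsilyloxy)phenyl]triisopropoxyborate | [Li+].CC(C)O[B-](OC(C)C)(OC(C)C)c1ccc(O[Si](C)(C)C(C)(C)C)c(O[Si](C)(C)C(C)(C)C)c1 | intermediate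
25 | [3,4-bis(tert-butyldimethylsilyloxy)phenyl]boronic acid | OB(O)c1ccc(O[Si](C)(C)C(C)(C)C)c(O[Si](C)(C)C(C)(C)C)c1 | intermediate
26 | (2S)-2-[3,4-bis(tert-butyldimethylsilyloxy)phenyl]-5-hydroxy-8-(3-methylbut-2-enyl)-7-(triisopropylsilyloxy)chroman-4-one | CC(C)=CCc1c(O[Si](C(C)C)(C(C)C)C(C)C)cc(O)c2c1O[C@H](c1ccc(O[Si](C)(C)C(C)(C)C)c(O[Si](C)(C)C(C)(C)C)c1)CC2=O | intermediate
27 | (2S)-2-[3,4-bis(tert-butyldimethylsilyloxy)phenyl]-5-hydroxy-8-[(2E)-4-hydroxy-3-methylbut-2-enyl]-7-(triisopropylsilyloxy)chroman-4-one | OC/C(C)=C/Cc1c(O[Si](C(C)C)(C(C)C)C(C)C)cc(O)c2c1O[C@H](c1ccc(O[Si](C)(C)C(C)(C)C)c(O[Si](C)(C)C(C)(C)C)c1)CC2=O | intermediate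
28 | (2E)-4-[(2S)-2-[3,4-bis(tert-butyldimethylsilyloxy)phenyl]-5-hydroxy-4-oxo-7-(triisopropylsilyloxy)chroman-8-yl]-2-methylbut-2-enyl acetate | CC(=O)OC/C(C)=C/Cc1c(O[Si](C(C)C)(C(C)C)C(C)C)cc(O)c2c1O[C@H](c1ccc(O[Si](C)(C)C(C)(C)C)c(O[Si](C)(C)C(C)(C)C)c1)CC2=O | intermediate
29 | Kanzonol S, (2E)-4-[(2S)-2-(3,4-dihydroxyphenyl)-5,7-dihydroxy-4-oxochroman-8-yl]-2-methylbut-2-enyl acetate | CC(=O)OC/C(C)=C/Cc1c(O)cc(O)c2c1O[C@H](c1ccc(O)c(O)c1)CC2=O | target

Total step count: 13.
Longest linear sequence: 10 steps (step 1 or step 2, then steps 3, 4, 5, 6, 7, 10, 11, 12, 13).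

Steps most likely to fail

**Step 3.**
- What may go wrong: the vinylogous-ester stabilisation of 4 may slow the first ring opening. The long heating then needed would let the siloxyalkyne decay, let the ketene acylate the phenol on oxygen, or leave the cascade stalled at the vinylcyclobutenone stage.
- Fallback: the same vinylketene is generated without heat by a photochemical Wolff rearrangement, the diazo ketone version of the benzannulation. It sets out from 8 and comes back to the route at 9, and through it at 13.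
- Ethyl vinyl ether is lithiated (t-BuLi, THF, −78 → 0 °C) to 1-ethoxyvinyllithium F1. Acylation with N-methoxy-N-methylacetamide gives 3-ethoxybut-3-en-2-one F2.
- LiHMDS and CF3CO2CH2CF3 convert this into 5-ethoxy-1,1,1-trifluorohex-5-ene-2,4-dione F3. Detrifluoroacetylative diazo transfer (MsN3, Et3N, H2O, MeCN) then gives 1-diazo-3-ethoxybut-3-en-2-one F4.
- Irradiation of this diazo ketone with 8 (254 nm, ClCH2CH2Cl, rt) releases nitrogen and forms 9. Warming to 80 °C completes the later pericyclic steps.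

**Step 10.**
- What may go wrong: carbopalladation of an electron-rich chromone may be slow. The peri hydroxy ketone may tie up the cationic divalent palladium, the electron-rich boronic acid may protodeboronate first, and facial selectivity may erode.
- Fallback: the hydroxyl stays masked during the palladium step, and C2 is set by kinetic resolution instead of by the C–C bond formation. It sets out from 18 (with 25), bypasses step 7 and comes back at 26.
- Addition of 25 to 18 under the more active achiral catalyst (Pd(OCOCF3)2, 2,2'-bipyridine, H2O, ClCH2CH2Cl, 60 °C) gives racemic 2-[3,4-bis(tert-butyldimethylsilyloxy)phenyl]-5-ethoxy-8-(3-methylbut-2-enyl)-7-(triisopropylsilyloxy)chroman-4-one F5.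
- Noyori–Ikariya transfer hydrogenation follows (RuCl(p-cymene)[(R,R)-TsDPEN], HCO2H/Et3N, EtOAc, rt). By the usual aryl ketone model it should reduce only the 2R enantiomer.
- This leaves the (2S)-5-ethoxyflavanone F6, which is separated by chromatography from the (2R,4R)-cis-flavan-4-ol F7.
- MgI2·OEt2 in THF at reflux then removes the ethyl group by chelation and iodide attack via the iodomagnesium phenolate F8. Aqueous work-up gives 26, whose enantiopurity is checked by chiral HPLC.

**Step 11.**
- What may go wrong: over-oxidation to the enal, incomplete conversion, or selenium attack at the enolisable C3 position of the flavanone.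
- Fallback: the oxidised terminus is rebuilt by cleavage and olefination. It sets out from 26 and comes back at 27.
- Lemieux–Johnson cleavage (OsO4 cat., NaIO4, 2,6-lutidine, dioxane/H2O) passes through the 8-(2,3-dihydroxy-3-methylbutyl)flavanone F9 and gives the 8-(2-oxoethyl)flavanone F10.
- Wittig reaction with the stabilised ylide Ph3P=C(CH3)CHO (PhMe, 60 °C) gives the (E)-enal, the 8-[(2E)-3-methyl-4-oxobut-2-enyl]flavanone F11.
- Luche reduction (NaBH4, CeCl3·7H2O, MeOH/THF, −78 °C) reduces the enal in preference to the hydrogen-bonded, electron-rich C4 ketone and gives 27.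

Further compounds
F1 | step 3 | 1-ethoxyvinyllithium | [Li]C(=C)OCC
F2 | step 3 | 3-ethoxybut-3-en-2-one | C=C(OCC)C(C)=O
F3 | step 3 | 5-ethoxy-1,1,1-trifluorohex-5-ene-2,4-dione | C=C(OCC)C(=O)CC(=O)C(F)(F)F
F4 | step 3 | 1-diazo-3-ethoxybut-3-en-2-one | C=C(OCC)C(=O)C=[N+]=[N-]
F5 | step 10 | racemic 2-[3,4-bis(tert-butyldimethylsilyloxy)phenyl]-5-ethoxy-8-(3-methylbut-2-enyl)-7-(triisopropylsilyloxy)chroman-4-one | CC(C)=CCc1c(O[Si](C(C)C)(C(C)C)C(C)C)cc(OCC)c2c1OC(c1ccc(O[Si](C)(C)C(C)(C)C)c(O[Si](C)(C)C(C)(C)C)c1)CC2=O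
F6 | step 10 | (2S)-2-[3,4-bis(tert-butyldimethylsilyloxy)phenyl]-5-ethoxy-8-(3-methylbut-2-enyl)-7-(triisopropylsilyloxy)chroman-4-one | CC(C)=CCc1c(O[Si](C(C)C)(C(C)C)C(C)C)cc(OCC)c2c1O[C@H](c1ccc(O[Si](C)(C)C(C)(C)C)c(O[Si](C)(C)C(C)(C)C)c1)CC2=O
F7 | step 10 | (2R,4R)-2-[3,4-bis(tert-butyldimethylsilyloxy)phenyl]-5-ethoxy-8-(3-methylbut-2-enyl)-7-(triisopropylsilyloxy)chroman-4-ol | CC(C)=CCc1c(O[Si](C(C)C)(C(C)C)C(C)C)cc(OCC)c2c1O[C@@H](c1ccc(O[Si](C)(C)C(C)(C)C)c(O[Si](C)(C)C(C)(C)C)c1)C[C@H]2O
F8 | step 10 | iodomagnesium 5-phenolate of 26 | CC(C)=CCc1c(O[Si](C(C)C)(C(C)C)C(C)C)cc(O[Mg]I)c2c1O[C@H](c1ccc(O[Si](C)(C)C(C)(C)C)c(O[Si](C)(C)C(C)(C)C)c1)CC2=O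
F9 | step 11 | (2S)-2-[3,4-bis(tert-butyldimethylsilyloxy)phenyl]-8-(2,3-dihydroxy-3-methylbutyl)-5-hydroxy-7-(triisopropylsilyloxy)chroman-4-one (both carbinol epimers) | CC(C)(O)C(O)Cc1c(O[Si](C(C)C)(C(C)C)C(C)C)cc(O)c2c1O[C@H](c1ccc(O[Si](C)(C)C(C)(C)C)c(O[Si](C)(C)C(C)(C)C)c1)CC2=O
F10 | step 11 | 2-[(2S)-2-[3,4-bis(tert-butyldimethylsilyloxy)phenyl]-5-hydroxy-4-oxo-7-(triisopropylsilyloxy)chroman-8-yl]acetaldehyde | O=CCc1c(O[Si](C(C)C)(C(C)C)C(C)C)cc(O)c2c1O[C@H](c1ccc(O[Si](C)(C)C(C)(C)C)c(O[Si](C)(C)C(C)(C)C)c1)CC2=O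
F11 | step 11 | (2E)-4-[(2S)-2-[3,4-bis(tert-butyldimethylsilyloxy)phenyl]-5-hydroxy-4-oxo-7-(triisopropylsilyloxy)chroman-8-yl]-2-methylbut-2-enal | O=C/C(C)=C/Cc1c(O[Si](C(C)C)(C(C)C)C(C)C)cc(O)c2c1O[C@H](c1ccc(O[Si](C)(C)C(C)(C)C)c(O[Si](C)(C)C(C)(C)C)c1)CC2=O
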